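All runs are simulated with made-up constants, noise included.

62.0% of the charge is what the epsilon flask had turned into product at 52 min. Its last interval gained 1.40 mM after 9.80 mM in the one before, so we read that flask as finished, with 38.0% of its charge not found as product. The decision for the next flask is whether the gamma run, charged like the eta run, is worth leaving until 130 min.

| flask | starting material | free catalyst | time |
|---|---|---|---|
| eta | 150 mM | 3.00 mM |  |
| epsilon | 60.0 mM | 3.00 mM |  |
| zeta | 150 mM | 1.50 mM |  |
| gamma | 150 mM | 3.00 mM | 130 min |

| run | time / min | [product] / mM |
|---|---|---|
| eta run | 3.0 | 1.3 |
| eta run | 9.0 | 3.3 |
| eta run | 17 | 8.6 |
| eta run | 27 | 19.7 |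
| eta run | 39 | 34.1 |
| eta run | 52 | 43.3 |
| epsilon run | 3.0 | 1.8 |
| epsilon run | 9.0 | 7.2 |
| epsilon run | 17 | 14.5 |
| epsilon run | 27 | 26.0 |
| epsilon run | 39 | 35.8 |
| epsilon run | 52 | 37.2 |
| zeta run | 3.0 | 0.3 |
| zeta run | 9.0 | 0 |
| zeta run | 17 | 2.7 |
| zeta run | 27 | 1.9 |
| zeta run | 39 | 3.3 |
| zeta run | 52 | 5.1 |

(standard deviation of a reading: 0.8 mM)

- reaction order in [starting material] at the outset, round the charge of the eta run, defined at two percent of the starting material turned into product (one fixed amount of product, the same in the runs compared)
- reaction order in [free catalyst] at the outset, round the charge of the eta run, defined at two percent of the starting material turned into product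
- product in the gamma run at 130 min, as a share of the starting material charged

- Overall: starting material -> product, with free catalyst as catalyst.
- Constant volume, constant temperature.
- The analysis sees a species whether free or bound.
- An order is taken over about fifteen percent of the charge, up and down.

The eta flask holds 28.9% of its charge at 52 min, a smaller share than the epsilon flask, and its gains are shrinking too, 9.20 mM after 14.4 mM. The share falls as the charge rises, yet the amounts of product stay close. Product formation does not speed up with more charge either: at 17 min the epsilon flask has 14.5 mM and the eta flask 8.6 mM.

We therefore assume a second route that consumes starting material at a rate growing with the square of its concentration, against a product rate that does not rise with the charge. In this reckoning a small charge goes to product, while a large charge gives a limiting amount: what stands above the level where the two routes are equal goes down the other route. We join these limits in the simplest way: the inverse square of the product made equals the inverse square of the charge plus the inverse square of the limit. This is a rough interpolation, not an exact integral. The last epsilon reading, taken as the end of that flask, puts the limit at 47.4 mM, and we call it the product ceiling, the amount this reckoning approaches at large charge.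

For the gamma charge the rule gives a share of 30.1%, which is 1.3 percentage points above the eta reading at 52 min. In our reckoning the extra time is worth that difference, and we would leave the charge as it is to test the rule.

The forecast gave −0.9 and 2 for the orders and 33% for the gamma run, on the view that “The sharp stop suggests catalyst death rather than equilibrium”, whereas our share comes from a loss of starting material. The simulation gives −0.28, 1.9 and 29.3%, which is 0.80 points below our share.

    free catalyst + starting material ⇌ catalyst-substrate complex, settled at all times (69.30 M⁻¹)
    catalyst-substrate complex + free catalyst → product + 2 free catalyst (792.0 M⁻¹ min⁻¹)
    free catalyst + impurity → spent catalyst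
    2 starting material → homo dimer (0.3882 M⁻¹ min⁻¹)

The loss we assumed is the homo dimer step, whose first half-life by itself at the gamma charge is 8.59 min, shorter than the 43.3 min the eta run needs to bring a quarter of its charge to product . The gamma run stands at 44.0 mM at 130 min, under the ceiling of 47.4 mM, which is 31.6% of its charge. With that step taken away, the simulated gamma run passes the ceiling, with 37.5% of its charge as product .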